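The last retrosynthetic cuts are the O5–CH3 and O7–CH3 bonds, so both phenols travel through the route as methyl ethers.
Central cut: in the pyran-4-one ring, C3 is a bare CH between the C4 ketone (on C4a of the benzene ring) and C2 (which holds O1 and the C13 chain). Cutting C3–C4 and C2=C3 leaves a one-carbon phosphorus ylide, a benzoate carbon (C4) and the carbonyl of an aryl tetradecanoate (C2, with O1 already on C8a).
The remaining cuts are O1–C2 (ester from tetradecanoyl chloride), C4–C4a (formylation) and the aryl–CH3 bonds at C6 and C8 (lithiation/methylation), which lead back to 1,3,5-trimethoxybenzene.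
Forward order: the benzene ring is bought, then come two C-methylations, formylation, release of one ortho phenol, attachment of the chain as an ester, and CHO → CO2H → silyl ester. The pyranone is the only ring made and closes in the ylide step. Demethylation ends the route.
Stereochemistry: there is none to set, and the only new double bond is endocyclic.

Key step: step 9

Remark: the target SMILES contains no stereocentre and no configurable double bond, so the compound is achiral and the route needs no stereocontrol.

Step 1
Reactants: 1 1,3,5-trimethoxybenzene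
Product: 3 2,4,6-trimethoxytoluene, via 2,4,6-trimethoxyphenyllithium 2 (not isolated)
Conditions: n-BuLi (1.1 equiv), THF, 0 °C → rt; MeI, 0 °C → rt
Reagents that add atoms: iodomethane, CI
Why: Directed ortho-metalation works because every ring CH of 1 lies between two methoxy groups that acidify it and hold the lithium, and aryllithium 2 is then C-methylated by SN2 displacement on iodomethane.

Step 2
Reactants: 3 2,4,6-trimethoxytoluene
Product: 5 1,3,5-trimethoxy-2,4-dimethylbenzene, via 2,4,6-trimethoxy-3-methylphenyllithium 4 (not isolated)
Conditions: n-BuLi, TMEDA, Et2O, 0 °C → rt; MeI, 0 °C → rt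
Reagents that add atoms: iodomethane, CI
Why: A second directed ortho-metalation should succeed because the two equivalent ring CH positions of 3 are each still flanked by two methoxy groups, and TMEDA makes ring lithiation fast enough to outrun lateral deprotonation of the methyl group.

Step 3
Reactants: 5 1,3,5-trimethoxy-2,4-dimethylbenzene
Product: 7 2,4,6-trimethoxy-3,5-dimethylbenzaldehyde, via benzylidene(dimethyl)iminium chloride 6 (not isolated)
Conditions: POCl3, DMF, 0 → 80 °C; then ice-water
Reagents that add atoms: N,N-dimethylformamide, CN(C)C=O; water, O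
Why: In this Vilsmeier–Haack formylation the single free ring position of 5 is ortho to two methoxy donors and para to the third, so the chloroiminium ion can attack only there, and water hydrolyses iminium salt 6 to the aldehyde.

Step 4
Reactants: 7 2,4,6-trimethoxy-3,5-dimethylbenzaldehyde
Product: 9 2-hydroxy-4,6-dimethoxy-3,5-dimethylbenzaldehyde, via aryloxydichloroborane chelate 8 (not isolated)
Conditions: BCl3 (1.1 equiv), CH2Cl2, −78 → 0 °C; then H2O
Reagents that add atoms: none
Why: In this chelation-directed aryl methyl ether cleavage, BCl3 bridges the aldehyde oxygen and one of the two equivalent ortho methoxy oxygens, chloride removes that methyl group, and six-membered chelate 8 ties up the Lewis acid so that about one equivalent leaves the other two ethers intact.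

Step 5
Reactants: 9 2-hydroxy-4,6-dimethoxy-3,5-dimethylbenzaldehyde; 10 tetradecanoyl chloride
Product: 11 2-formyl-3,5-dimethoxy-4,6-dimethylphenyl tetradecanoate
Conditions: Et3N, DMAP (cat.), CH2Cl2, 0 °C → rt
Reagents that add atoms: none
Why: DMAP-catalysed O-acylation of a phenol with an acid chloride should work here because the acylpyridinium ion is reactive enough to esterify the hydrogen-bonded, doubly flanked hydroxyl group, and the aldehyde is inert under these conditions.

Step 6
Reactants: 11 2-formyl-3,5-dimethoxy-4,6-dimethylphenyl tetradecanoate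
Product: 12 2,4-dimethoxy-3,5-dimethyl-6-(tetradecanoyloxy)benzoic acid
Conditions: NaClO2, NaH2PO4, 2-methyl-2-butene, t-BuOH/THF/H2O, 0 °C → rt; extraction at pH about 4, acid used without delay
Reagents that add atoms: sodium chlorite, [Na+].[O-]Cl=O
Why: In the Pinnick oxidation chlorous acid adds to the aldehyde and fragments to the acid at a buffered pH where the aryl ester is not hydrolysed, the fully substituted ring offers no site for chlorination, and the alkene takes up the hypochlorous acid.

Step 7
Reactants: 12 2,4-dimethoxy-3,5-dimethyl-6-(tetradecanoyloxy)benzoic acid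
Product: 13 tert-butyldimethylsilyl 2,4-dimethoxy-3,5-dimethyl-6-(tetradecanoyloxy)benzoate
Conditions: TBSCl, imidazole, DMF, 0 °C → rt
Reagents that add atoms: tert-butyldimethylsilyl chloride, CC(C)(C)[Si](C)(C)Cl
Why: Silyl ester formation through the silylimidazolium ion takes place at the carboxylate oxygen, two atoms away from the crowded ring carbon, so the flanking groups do not hinder it, and the tert-butyldimethylsilyl ester is robust enough to be handled under dry conditions.

Step 8
Reactants: 14 methyltriphenylphosphonium bromide; 15 chlorotrimethylsilane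
Product: 18 (trimethylsilyl)methylenetriphenylphosphorane, via methylenetriphenylphosphorane 16 (not isolated), via (trimethylsilylmethyl)triphenylphosphonium chloride 17 (not isolated)
Conditions: 14 (2 equiv), n-BuLi (2 equiv), THF, 0 °C; 15 (1 equiv), 0 °C → rt; salts filtered off under Ar, THF solution used at once
Reagents that add atoms: none
Why: This is C-silylation of a non-stabilised ylide followed by transylidation, in which 16 attacks silicon to give salt 17, whose silyl-flanked CH2 is more acidic than a P-methyl group, so the second equivalent of 16 deprotonates it and drops out as the methylphosphonium chloride.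

Step 9
Reactants: 13 tert-butyldimethylsilyl 2,4-dimethoxy-3,5-dimethyl-6-(tetradecanoyloxy)benzoate; 18 (trimethylsilyl)methylenetriphenylphosphorane
Product: 20 5,7-dimethoxy-6,8-dimethyl-2-tridecyl-4H-chromen-4-one, via aroylmethylenetriphenylphosphorane 19 (not isolated)
Conditions: 18 (1.2 equiv, solution from step 8), THF, 0 °C → rt, then reflux
Reagents that add atoms: none
Why: The carbanionic carbon of 18 adds to the silyl ester carbonyl of 13 and tert-butyldimethylsilanolate leaves; the silanolate then strips the C-bound SiMe3 group from the resulting α-silyl acylphosphonium ion, so the stabilised phosphorane 19 (C3–C4 made) arises from one equivalent of ylide without extra base, and the strong Si–O–Si bond makes this stage irreversible. On heating, the ylide carbon of 19 adds to the neighbouring tetradecanoate carbonyl in a 6-exo-trig closure (ring atoms C3, C4, C4a, C8a, O1, C2), the alkoxide binds phosphorus to give an oxaphosphetane, and its cycloreversion expels triphenylphosphine oxide and leaves C2=C3, with the aryloxy oxygen kept as O1 and the chain already on C2. The closest known reaction type is this same one-pot chromone synthesis from silyl esters of O-acylsalicylic acids and the silylated ylide, that is, ylide C-acylation followed by intramolecular Wittig olefination of an ester carbonyl, which also covers aliphatic O-acyl groups. No stereocentre is created and the new double bond is endocyclic in a six-membered ring, so no geometry has to be controlled. The selectivity needed is attack at the silyl ester rather than at the aryl ester or its α-CH2: the silyl ester is the better acyl donor because its leaving group is consumed at once by desilylation, the aryl ester belongs to a di-ortho-substituted, electron-rich phenol (a poor leaving group), and the ylide is kept near one equivalent and added cold. The methoxy and acyloxy groups beside the benzoate carbon slow the first addition, which is why time at room temperature is allowed before reflux and why this step heads the risk list.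

Step 10
Reactants: 20 5,7-dimethoxy-6,8-dimethyl-2-tridecyl-4H-chromen-4-one
Product: 21 5,7-dihydroxy-6,8-dimethyl-2-tridecyl-4H-chromen-4-one
Conditions: BBr3 (5 equiv), CH2Cl2, −78 °C → rt; then H2O
Reagents that add atoms: none
Why: In this Lewis-acid aryl methyl ether cleavage the 5-ether is activated by boron chelation to the C4 carbonyl, the 7-ether is twisted out of conjugation by its two methyl neighbours and so binds boron readily, the chromone and the alkyl chain are inert, and any Wessely–Moser ring opening and reclosure would be degenerate on this symmetric A ring.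

Compound list
1 | 1,3,5-trimethoxybenzene | COc1cc(OC)cc(OC)c1 | starting material
2 | 2,4,6-trimethoxyphenyllithium | [Li]c1c(OC)cc(OC)cc1OC | intermediate
3 | 2,4,6-trimethoxytoluene | COc1cc(OC)c(C)c(OC)c1 | intermediate
4 | 2,4,6-trimethoxy-3-methylphenyllithium | [Li]c1c(OC)cc(OC)c(C)c1OC | intermediate
5 | 1,3,5-trimethoxy-2,4-dimethylbenzene | COc1cc(OC)c(C)c(OC)c1C | intermediate
6 | N,N-dimethyl-1-(2,4,6-trimethoxy-3,5-dimethylphenyl)methaniminium chloride | COc1c(C)c(OC)c(C)c(OC)c1C=[N+](C)C.[Cl-] | intermediate
7 | 2,4,6-trimethoxy-3,5-dimethylbenzaldehyde | COc1c(C)c(OC)c(C)c(OC)c1C=O | intermediate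
8 | dichloro(2-formyl-3,5-dimethoxy-4,6-dimethylphenoxy)borane (chelated to the formyl oxygen) | COc1c(C)c(OC)c(C)c(OB(Cl)Cl)c1C=O | intermediate
9 | 2-hydroxy-4,6-dimethoxy-3,5-dimethylbenzaldehyde | COc1c(C)c(OC)c(C)c(O)c1C=O | intermediate
10 | tetradecanoyl chloride | CCCCCCCCCCCCCC(=O)Cl | starting material
11 | 2-formyl-3,5-dimethoxy-4,6-dimethylphenyl tetradecanoate | CCCCCCCCCCCCCC(=O)Oc1c(C)c(OC)c(C)c(OC)c1C=O | intermediate
12 | 2,4-dimethoxy-3,5-dimethyl-6-(tetradecanoyloxy)benzoic acid | CCCCCCCCCCCCCC(=O)Oc1c(C)c(OC)c(C)c(OC)c1C(=O)O | intermediate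
13 | tert-butyldimethylsilyl 2,4-dimethoxy-3,5-dimethyl-6-(tetradecanoyloxy)benzoate | CCCCCCCCCCCCCC(=O)Oc1c(C)c(OC)c(C)c(OC)c1C(=O)O[Si](C)(C)C(C)(C)C | intermediate
14 | methyltriphenylphosphonium bromide | C[P+](c1ccccc1)(c1ccccc1)c1ccccc1.[Br-] | starting material
15 | chlorotrimethylsilane | C[Si](C)(C)Cl | starting material
16 | methylenetriphenylphosphorane | C=P(c1ccccc1)(c1ccccc1)c1ccccc1 | intermediate
17 | (trimethylsilylmethyl)triphenylphosphonium chloride | C[Si](C)(C)C[P+](c1ccccc1)(c1ccccc1)c1ccccc1.[Cl-] | intermediate
18 | (trimethylsilyl)methylenetriphenylphosphorane | C[Si](C)(C)C=P(c1ccccc1)(c1ccccc1)c1ccccc1 | intermediate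
19 | 3,5-dimethoxy-4,6-dimethyl-2-[(triphenyl-λ5-phosphanylidene)acetyl]phenyl tetradecanoate | CCCCCCCCCCCCCC(=O)Oc1c(C)c(OC)c(C)c(OC)c1C(=O)C=P(c1ccccc1)(c1ccccc1)c1ccccc1 | intermediate
20 | 5,7-dimethoxy-6,8-dimethyl-2-tridecyl-4H-chromen-4-one | CCCCCCCCCCCCCc1cc(=O)c2c(OC)c(C)c(OC)c(C)c2o1 | intermediate
21 | 5,7-dihydroxy-6,8-dimethyl-2-tridecyl-4H-chromen-4-one | CCCCCCCCCCCCCc1cc(=O)c2c(O)c(C)c(O)c(C)c2o1 | target

Total step count: 10. Longest linear sequence: 9 (steps 1–7, 9, 10). Step 8 is a one-step side branch.

Steps most likely to fail

Step 9. The bulky ylide may add too slowly to the doubly flanked silyl ester carbonyl. Acyl transfer from the aryl tetradecanoate to the ylide (loss of the chain from the arene) or deprotonation next to the ester could then take over. The fallback sets out from 5 and comes back at 20. It brings C3 and C4 in together as an acetyl group and forms C2–C3 by an enolate acyl shift, so the reacting carbon sits one atom further from the crowded ring.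
- Friedel–Crafts acetylation of 5 (AcCl, TiCl4, CH2Cl2, 0 °C) should give 1-(2,4,6-trimethoxy-3,5-dimethylphenyl)ethanone F1.
- Chelation-directed cleavage with BCl3 should free one ortho phenol to give 1-(2-hydroxy-4,6-dimethoxy-3,5-dimethylphenyl)ethanone F2.
- Acylation with 10 (Et3N, DMAP) should give 2-acetyl-3,5-dimethoxy-4,6-dimethylphenyl tetradecanoate F3.
- Baker–Venkataraman rearrangement (KOt-Bu, THF) should give 1-(2-hydroxy-4,6-dimethoxy-3,5-dimethylphenyl)hexadecane-1,3-dione F4.
- Acid-catalysed cyclodehydration (cat. H2SO4, AcOH, heat) should close the pyranone to 20.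

Step 6. Oxidation at the flanked aldehyde may be slow. Hydrolysis of the aryl ester or protodecarboxylation of the electron-rich acid could then erode the material. The fallback sets out from 5 and comes back at 12. It introduces the carboxyl carbon at the acid oxidation level, so no oxidation is needed.
- Lithiation of 5 (n-BuLi, TMEDA, Et2O) should give 2,4,6-trimethoxy-3,5-dimethylphenyllithium F5.
- Quenching with allyl chloroformate should give prop-2-en-1-yl 2,4,6-trimethoxy-3,5-dimethylbenzoate F6.
- BCl3 directed by the ester carbonyl should give prop-2-en-1-yl 2-hydroxy-4,6-dimethoxy-3,5-dimethylbenzoate F7.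
- Acylation with 10 (Et3N, DMAP) should give prop-2-en-1-yl 2,4-dimethoxy-3,5-dimethyl-6-(tetradecanoyloxy)benzoate F8.
- Neutral Tsuji–Trost-type deallylation (cat. Pd(PPh3)4, PhSiH3, CH2Cl2, rt) should release 12 without touching the aryl ester.

Step 4. All three ethers are twisted by two ortho neighbours and are therefore labile, so cleavage may not stop after one methyl group or may stray to the 4-ether. The fallback sets out from 7 and comes back at 9. It replaces selective cleavage with selective alkylation.
- Exhaustive demethylation (excess BBr3, CH2Cl2) should give 2,4,6-trihydroxy-3,5-dimethylbenzaldehyde F9.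
- Dimethyl sulfate (2 equiv) with K2CO3 in acetone should then methylate the 4-hydroxyl and one ortho hydroxyl, while the last one, locked in a hydrogen bond to the aldehyde, stays free. This gives 9.

Further compounds
F1 | step 9 | 1-(2,4,6-trimethoxy-3,5-dimethylphenyl)ethanone | CC(=O)c1c(OC)c(C)c(OC)c(C)c1OC
F2 | step 9 | 1-(2-hydroxy-4,6-dimethoxy-3,5-dimethylphenyl)ethanone | CC(=O)c1c(O)c(C)c(OC)c(C)c1OC
F3 | step 9 | 2-acetyl-3,5-dimethoxy-4,6-dimethylphenyl tetradecanoate | CCCCCCCCCCCCCC(=O)Oc1c(C)c(OC)c(C)c(OC)c1C(C)=O
F4 | step 9 | 1-(2-hydroxy-4,6-dimethoxy-3,5-dimethylphenyl)hexadecane-1,3-dione | CCCCCCCCCCCCCC(=O)CC(=O)c1c(O)c(C)c(OC)c(C)c1OC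
F5 | step 6 | 2,4,6-trimethoxy-3,5-dimethylphenyllithium | [Li]c1c(OC)c(C)c(OC)c(C)c1OC
F6 | step 6 | prop-2-en-1-yl 2,4,6-trimethoxy-3,5-dimethylbenzoate | C=CCOC(=O)c1c(OC)c(C)c(OC)c(C)c1OC
F7 | step 6 | prop-2-en-1-yl 2-hydroxy-4,6-dimethoxy-3,5-dimethylbenzoate | C=CCOC(=O)c1c(O)c(C)c(OC)c(C)c1OC
F8 | step 6 | prop-2-en-1-yl 2,4-dimethoxy-3,5-dimethyl-6-(tetradecanoyloxy)benzoate | CCCCCCCCCCCCCC(=O)Oc1c(C)c(OC)c(C)c(OC)c1C(=O)OCC=C
F9 | step 4 | 2,4,6-trihydroxy-3,5-dimethylbenzaldehyde | Cc1c(O)c(C)c(O)c(C=O)c1O
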